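Ring B is taken apart at its B2–B3 and B1–B6 bonds (rings lettered A to G from the 2,4,6-trioxygenated end). A thermal cyclobutenone–ynol ether benzannulation closes this ring in one operation around two aryl ether oxygens that arrive ready-made. B4, flanked by the oxygenated carbons B3 and B5, brings its oxygen to ring C from an aryloxyacetic acid; B1, para to it, brings its oxygen to ring A from the ynol ether. This spares the route an arylation at the doubly ortho-oxygenated carbon B4. The precursors are a racemic 4-aryloxy-3-ethoxycyclobutenone whose aryloxy group is the permethylated CDEFG pentamer, built by four Ullmann coupling/Baeyer–Villiger cycles, and 2,4,6-trimethoxyphenyl ethynyl ether.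

Key step: step 14

Assumption: every hydroxyl is carried as a methyl ether and the B5 oxygen as the ethyl ether delivered by ethoxyacetylene, because one BBr3 treatment removes both kinds of alkyl group; racemic compounds are drawn as one enantiomer.

Shorthand in names: FG-O = 3,5-dimethoxy-4-(3,4,5-trimethoxyphenoxy)phenoxy; EFG-O = 3,4,5-trimethoxy-2-(FG-O)phenoxy; DEFG-O = 3,5-dimethoxy-4-(EFG-O)phenoxy; CDEFG-O = 3,4,5-trimethoxy-2-(DEFG-O)phenoxy.

Step 1
Reactants: 1 3,4,5-trimethoxyphenol; 2 4-bromo-3,5-dimethoxybenzaldehyde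
Product: 3 FG aldehyde, 3,5-dimethoxy-4-(3,4,5-trimethoxyphenoxy)benzaldehyde
Conditions: CuI (10 mol %), picolinic acid (20 mol %), K3PO4 (2 equiv), DMSO, 90 °C, Ar
Reagents that add atoms: none
Why: Ullmann diaryl ether synthesis in which the electron-rich, unhindered phenoxide of 1 couples at a C–Br bond activated by the para formyl group, with a CuI/picolinic acid system suited to aryl halides carrying two ortho substituents.

Step 2
Reactants: 3 FG aldehyde
Product: 5 FG phenol, 3,5-dimethoxy-4-(3,4,5-trimethoxyphenoxy)phenol, via FG aryl formate 4 (not isolated)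
Conditions: mCPBA (1.3 equiv), CH2Cl2, 0 °C to rt; then K2CO3 (cat.), MeOH, rt
Reagents that add atoms: mCPBA, O=C(OO)c1cccc(Cl)c1
Why: Baeyer–Villiger oxidation (Dakin-type) in which the electron-rich aryl group migrates in preference to hydrogen, followed by base-catalysed methanolysis of the formate, which leaves all aryl ethers untouched.

Step 3
Reactants: 5 FG phenol; 6 2-bromo-3,4,5-trimethoxybenzaldehyde
Product: 7 EFG aldehyde, 3,4,5-trimethoxy-2-(FG-O)benzaldehyde
Conditions: CuI (10 mol %), picolinic acid (20 mol %), K3PO4 (2 equiv), DMSO, 90 °C, Ar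
Reagents that add atoms: none
Why: Ullmann diaryl ether synthesis between an unhindered phenoxide and a bromide whose ortho formyl group activates the C–Br bond and can assist the copper insertion.

Step 4
Reactants: 7 EFG aldehyde
Product: 9 EFG phenol, 3,4,5-trimethoxy-2-(FG-O)phenol, via EFG aryl formate 8 (not isolated)
Conditions: mCPBA (1.3 equiv), CH2Cl2, 0 °C to rt; then K2CO3 (cat.), MeOH, rt
Reagents that add atoms: mCPBA, O=C(OO)c1cccc(Cl)c1
Why: Baeyer–Villiger oxidation of a benzaldehyde with ortho aryloxy and para methoxy donors, which favour aryl migration, followed by methanolysis of the formate.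

Step 5
Reactants: 9 EFG phenol; 2 4-bromo-3,5-dimethoxybenzaldehyde
Product: 10 DEFG aldehyde, 3,5-dimethoxy-4-(EFG-O)benzaldehyde
Conditions: CuI (20 mol %), picolinic acid (40 mol %), K3PO4 (2 equiv), 2 (1.5 equiv), DMSO, 100 °C, Ar
Reagents that add atoms: none
Why: Ullmann diaryl ether synthesis at the same formyl-activated C–Br bond as in step 1, with more catalyst and excess bromide to offset the single ortho aryloxy substituent of the phenoxide.

Step 6
Reactants: 10 DEFG aldehyde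
Product: 12 DEFG phenol, 3,5-dimethoxy-4-(EFG-O)phenol, via DEFG aryl formate 11 (not isolated)
Conditions: mCPBA (1.3 equiv), CH2Cl2, 0 °C to rt; then K2CO3 (cat.), MeOH, rt
Reagents that add atoms: mCPBA, O=C(OO)c1cccc(Cl)c1
Why: Baeyer–Villiger oxidation with migration of the para-aryloxy-substituted aryl group, as in step 2, followed by methanolysis of the formate.

Step 7
Reactants: 12 DEFG phenol; 6 2-bromo-3,4,5-trimethoxybenzaldehyde
Product: 13 CDEFG aldehyde, 3,4,5-trimethoxy-2-(DEFG-O)benzaldehyde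
Conditions: CuI (10 mol %), picolinic acid (20 mol %), K3PO4 (2 equiv), DMSO, 90 °C, Ar
Reagents that add atoms: none
Why: Ullmann diaryl ether synthesis repeating step 3, since the phenoxide of 12 is again unhindered and the bromide is activated by its ortho formyl group.

Step 8
Reactants: 13 CDEFG aldehyde
Product: 15 CDEFG phenol, 3,4,5-trimethoxy-2-(DEFG-O)phenol, via CDEFG aryl formate 14 (not isolated)
Conditions: mCPBA (1.3 equiv), CH2Cl2, 0 °C to rt; then K2CO3 (cat.), MeOH, rt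
Reagents that add atoms: mCPBA, O=C(OO)c1cccc(Cl)c1
Why: Baeyer–Villiger oxidation repeating step 4 on the same ortho-aryloxy benzaldehyde type, followed by methanolysis of the formate.

Step 9
Reactants: 15 CDEFG phenol; 16 methyl bromoacetate
Product: 18 (CDEFG-O)acetic acid, via methyl aryloxyacetate 17 (not isolated)
Conditions: K2CO3, DMF, 50 °C; then LiOH, THF/H2O, rt; aq. HCl work-up
Reagents that add atoms: lithium hydroxide, [Li+].[OH-]
Why: Williamson ether synthesis on the phenoxide followed by ester saponification, two operations to which methyl and diaryl ethers are inert.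

Step 10
Reactants: 18 (CDEFG-O)acetic acid; 19 ethoxyacetylene
Product: 22 racemic 4-(CDEFG-O)-3-ethoxycyclobut-2-en-1-one, via aryloxyacetyl chloride 20 (not isolated), via aryloxyketene 21 (not isolated)
Conditions: (COCl)2, DMF (cat.), CH2Cl2, 0 °C to rt, evaporate; then 19 (4 equiv), Et3N (1.5 equiv, slow addition), CH2Cl2, 0 °C to rt; chromatography on Et3N-deactivated silica
Reagents that add atoms: none
Why: Acid chloride formation, dehydrochlorination to the aryloxyketene and ketene–ynol ether [2+2] cycloaddition, in which the nucleophilic terminal carbon of 19 bonds to the ketene carbonyl carbon so that ethoxy ends at C3 and aryloxy at C4; the C4 stereocentre forms as a racemate, which is harmless because step 14 destroys it.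

Step 11
Reactants: 23 2,4,6-trimethoxybenzaldehyde
Product: 25 2,4,6-trimethoxyphenol, via trimethoxyphenyl formate 24 (not isolated)
Conditions: mCPBA (1.2 equiv), CH2Cl2, 0 °C to rt; then K2CO3 (cat.), MeOH, rt, Ar
Reagents that add atoms: mCPBA, O=C(OO)c1cccc(Cl)c1
Why: Baeyer–Villiger oxidation of a benzaldehyde with two ortho and one para methoxy donor, the most favourable case for aryl migration, followed by methanolysis of the formate.

Step 12
Reactants: 25 2,4,6-trimethoxyphenol; 26 trichloroethylene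
Product: 27 (E)-1,2-dichlorovinyl 2,4,6-trimethoxyphenyl ether
Conditions: K2CO3, 26 (1.5 equiv), DMF, 70 °C
Reagents that add atoms: none
Why: Nucleophilic vinylic substitution by elimination–addition, in which base converts 26 into dichloroacetylene and the phenoxide adds to it in anti fashion, which should give the E vinyl ether.

Step 13
Reactants: 27 (E)-1,2-dichlorovinyl 2,4,6-trimethoxyphenyl ether
Product: 30 ethynyl 2,4,6-trimethoxyphenyl ether, via chloroethynyl ether 28 (not isolated), via lithium acetylide 29 (not isolated)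
Conditions: n-BuLi (2.2 equiv), THF, −78 °C to −40 °C; then H2O, −78 °C; used at once as a solution
Reagents that add atoms: none
Why: Dehydrochlorination by n-BuLi to the chloroalkyne, chlorine–lithium exchange to the acetylide and protonation, the standard alkynyl ether synthesis from dichlorovinyl ethers, run cold so that the arene is not lithiated.

Step 14
Reactants: 22 racemic 4-(CDEFG-O)-3-ethoxycyclobut-2-en-1-one; 30 ethynyl 2,4,6-trimethoxyphenyl ether
Product: 35 protected heptamer, 2-(CDEFG-O)-3-ethoxy-5-(2,4,6-trimethoxyphenoxy)phenol, via vinylketene 31 (not isolated), via vinylcyclobutenone 32 (not isolated), via dienylketene 33 (not isolated), via cyclohexadienone 34 (not isolated)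
Conditions: 30 (3 equiv), toluene (degassed), 80 °C then 110 °C, sealed tube
Reagents that add atoms: none
Why: Thermal 4π electrocyclic opening of 22, with the C4 aryloxy donor rotating outward, should give vinylketene 31, which the electron-rich ynol ether 30 traps in a [2+2] cycloaddition (its CH carbon bonds to the ketene carbonyl carbon, forming B2–B3, and its oxygen-bearing carbon to the ketene α-carbon, forming B1–B6) to give vinylcyclobutenone 32. A second 4π opening gives dienylketene 33, which closes ring B by a thermal disrotatory 6π electrocyclisation between the ketene carbon (B3) and the aryloxy-bearing vinyl terminus (B4), and dienone 34 tautomerises to the phenol. The closest known reaction type is the Danheiser benzannulation of cyclobutenones with alkoxy- and siloxyacetylenes, which gives resorcinol monoethers. No stereocentre is created, and the racemic centre of 22 is erased in the first ring opening. The only selectivity needed is the regiochemistry of the [2+2], and the polarisation of the ynol ether by its oxygen secures it, placing the ring A oxygen meta to the new B3 hydroxyl and para to the ring C oxygen. The excess of 30, which has no alkyl hydrogen for a retro-ene fragmentation, should suppress ketene dimerisation.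

Step 15
Reactants: 35 protected heptamer
Product: 36 target heptamer CNP0292517.0
Conditions: BBr3 (40 equiv), CH2Cl2, −78 °C to rt, Ar; then H2O, 0 °C; chromatography on Sephadex LH-20 under Ar
Reagents that add atoms: none
Why: Lewis acid dealkylation of aryl alkyl ethers, in which BBr3 coordinates each alkoxy oxygen and bromide removes methyl or ethyl by SN2, while the six diaryl ether bonds offer no sp3 carbon and should survive.

Compound list
1 | 3,4,5-trimethoxyphenol | COc1cc(O)cc(OC)c1OC | starting material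
2 | 4-bromo-3,5-dimethoxybenzaldehyde | O=Cc1cc(OC)c(Br)c(OC)c1 | starting material
3 | FG aldehyde, 3,5-dimethoxy-4-(3,4,5-trimethoxyphenoxy)benzaldehyde | O=Cc1cc(OC)c(Oc2cc(OC)c(OC)c(OC)c2)c(OC)c1 | intermediate
4 | FG aryl formate, 3,5-dimethoxy-4-(3,4,5-trimethoxyphenoxy)phenyl formate | O=COc1cc(OC)c(Oc2cc(OC)c(OC)c(OC)c2)c(OC)c1 | intermediate
5 | FG phenol, 3,5-dimethoxy-4-(3,4,5-trimethoxyphenoxy)phenol | Oc1cc(OC)c(Oc2cc(OC)c(OC)c(OC)c2)c(OC)c1 | intermediate
6 | 2-bromo-3,4,5-trimethoxybenzaldehyde | O=Cc1cc(OC)c(OC)c(OC)c1Br | starting material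
7 | EFG aldehyde, 3,4,5-trimethoxy-2-(FG-O)benzaldehyde | O=Cc1cc(OC)c(OC)c(OC)c1Oc1cc(OC)c(Oc2cc(OC)c(OC)c(OC)c2)c(OC)c1 | intermediate
8 | EFG aryl formate, 3,4,5-trimethoxy-2-(FG-O)phenyl formate | O=COc1cc(OC)c(OC)c(OC)c1Oc1cc(OC)c(Oc2cc(OC)c(OC)c(OC)c2)c(OC)c1 | intermediate
9 | EFG phenol, 3,4,5-trimethoxy-2-(FG-O)phenol | Oc1cc(OC)c(OC)c(OC)c1Oc1cc(OC)c(Oc2cc(OC)c(OC)c(OC)c2)c(OC)c1 | intermediate
10 | DEFG aldehyde, 3,5-dimethoxy-4-(EFG-O)benzaldehyde | O=Cc1cc(OC)c(Oc2cc(OC)c(OC)c(OC)c2Oc2cc(OC)c(Oc3cc(OC)c(OC)c(OC)c3)c(OC)c2)c(OC)c1 | intermediate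
11 | DEFG aryl formate, 3,5-dimethoxy-4-(EFG-O)phenyl formate | O=COc1cc(OC)c(Oc2cc(OC)c(OC)c(OC)c2Oc2cc(OC)c(Oc3cc(OC)c(OC)c(OC)c3)c(OC)c2)c(OC)c1 | intermediate
12 | DEFG phenol, 3,5-dimethoxy-4-(EFG-O)phenol | Oc1cc(OC)c(Oc2cc(OC)c(OC)c(OC)c2Oc2cc(OC)c(Oc3cc(OC)c(OC)c(OC)c3)c(OC)c2)c(OC)c1 | intermediate
13 | CDEFG aldehyde, 3,4,5-trimethoxy-2-(DEFG-O)benzaldehyde | O=Cc1cc(OC)c(OC)c(OC)c1Oc1cc(OC)c(Oc2cc(OC)c(OC)c(OC)c2Oc2cc(OC)c(Oc3cc(OC)c(OC)c(OC)c3)c(OC)c2)c(OC)c1 | intermediate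
14 | CDEFG aryl formate, 3,4,5-trimethoxy-2-(DEFG-O)phenyl formate | O=COc1cc(OC)c(OC)c(OC)c1Oc1cc(OC)c(Oc2cc(OC)c(OC)c(OC)c2Oc2cc(OC)c(Oc3cc(OC)c(OC)c(OC)c3)c(OC)c2)c(OC)c1 | intermediate
15 | CDEFG phenol, 3,4,5-trimethoxy-2-(DEFG-O)phenol | Oc1cc(OC)c(OC)c(OC)c1Oc1cc(OC)c(Oc2cc(OC)c(OC)c(OC)c2Oc2cc(OC)c(Oc3cc(OC)c(OC)c(OC)c3)c(OC)c2)c(OC)c1 | intermediate
16 | methyl bromoacetate | COC(=O)CBr | starting material
17 | methyl (CDEFG-O)acetate | COC(=O)COc1cc(OC)c(OC)c(OC)c1Oc1cc(OC)c(Oc2cc(OC)c(OC)c(OC)c2Oc2cc(OC)c(Oc3cc(OC)c(OC)c(OC)c3)c(OC)c2)c(OC)c1 | intermediate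
18 | (CDEFG-O)acetic acid | OC(=O)COc1cc(OC)c(OC)c(OC)c1Oc1cc(OC)c(Oc2cc(OC)c(OC)c(OC)c2Oc2cc(OC)c(Oc3cc(OC)c(OC)c(OC)c3)c(OC)c2)c(OC)c1 | intermediate
19 | ethoxyacetylene | CCOC#C | starting material
20 | (CDEFG-O)acetyl chloride | ClC(=O)COc1cc(OC)c(OC)c(OC)c1Oc1cc(OC)c(Oc2cc(OC)c(OC)c(OC)c2Oc2cc(OC)c(Oc3cc(OC)c(OC)c(OC)c3)c(OC)c2)c(OC)c1 | intermediate
21 | (CDEFG-O)ketene | O=C=COc1cc(OC)c(OC)c(OC)c1Oc1cc(OC)c(Oc2cc(OC)c(OC)c(OC)c2Oc2cc(OC)c(Oc3cc(OC)c(OC)c(OC)c3)c(OC)c2)c(OC)c1 | intermediate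
22 | racemic 4-(CDEFG-O)-3-ethoxycyclobut-2-en-1-one (one enantiomer drawn) | CCOC1=CC(=O)[C@H]1Oc1cc(OC)c(OC)c(OC)c1Oc1cc(OC)c(Oc2cc(OC)c(OC)c(OC)c2Oc2cc(OC)c(Oc3cc(OC)c(OC)c(OC)c3)c(OC)c2)c(OC)c1 | intermediate
23 | 2,4,6-trimethoxybenzaldehyde | COc1cc(OC)c(C=O)c(OC)c1 | starting material
24 | 2,4,6-trimethoxyphenyl formate | COc1cc(OC)c(OC=O)c(OC)c1 | intermediate
25 | 2,4,6-trimethoxyphenol | COc1cc(OC)c(O)c(OC)c1 | intermediate
26 | trichloroethylene | ClC=C(Cl)Cl | starting material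
27 | (E)-1,2-dichlorovinyl 2,4,6-trimethoxyphenyl ether | COc1cc(OC)c(O/C(Cl)=C\Cl)c(OC)c1 | intermediate
28 | chloroethynyl 2,4,6-trimethoxyphenyl ether | COc1cc(OC)c(OC#CCl)c(OC)c1 | intermediate
29 | lithium (2,4,6-trimethoxyphenoxy)acetylide | COc1cc(OC)c(OC#C[Li])c(OC)c1 | intermediate
30 | ethynyl 2,4,6-trimethoxyphenyl ether | COc1cc(OC)c(OC#C)c(OC)c1 | intermediate
31 | vinylketene, (Z)-4-(CDEFG-O)-3-ethoxybuta-1,3-dien-1-one | O=C=C/C(OCC)=C/Oc1cc(OC)c(OC)c(OC)c1Oc1cc(OC)c(Oc2cc(OC)c(OC)c(OC)c2Oc2cc(OC)c(Oc3cc(OC)c(OC)c(OC)c3)c(OC)c2)c(OC)c1 | intermediate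
32 | vinylcyclobutenone, racemic 4-[(Z)-2-(CDEFG-O)-1-ethoxyethenyl]-3-(2,4,6-trimethoxyphenoxy)cyclobut-2-en-1-one (one enantiomer drawn) | COc1cc(OC)c(OC2=CC(=O)[C@@H]2/C(OCC)=C/Oc2cc(OC)c(OC)c(OC)c2Oc2cc(OC)c(Oc3cc(OC)c(OC)c(OC)c3Oc3cc(OC)c(Oc4cc(OC)c(OC)c(OC)c4)c(OC)c3)c(OC)c2)c(OC)c1 | intermediate
33 | dienylketene, (3E,5Z)-6-(CDEFG-O)-5-ethoxy-3-(2,4,6-trimethoxyphenoxy)hexa-1,3,5-trien-1-one | O=C=C/C(Oc1c(OC)cc(OC)cc1OC)=C\C(OCC)=C\Oc1cc(OC)c(OC)c(OC)c1Oc1cc(OC)c(Oc2cc(OC)c(OC)c(OC)c2Oc2cc(OC)c(Oc3cc(OC)c(OC)c(OC)c3)c(OC)c2)c(OC)c1 | intermediate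
34 | cyclohexadienone, racemic 6-(CDEFG-O)-5-ethoxy-3-(2,4,6-trimethoxyphenoxy)cyclohexa-2,4-dien-1-one (one enantiomer drawn) | O=C1C=C(Oc2c(OC)cc(OC)cc2OC)C=C(OCC)[C@H]1Oc1cc(OC)c(OC)c(OC)c1Oc1cc(OC)c(Oc2cc(OC)c(OC)c(OC)c2Oc2cc(OC)c(Oc3cc(OC)c(OC)c(OC)c3)c(OC)c2)c(OC)c1 | intermediate
35 | protected heptamer, 2-(CDEFG-O)-3-ethoxy-5-(2,4,6-trimethoxyphenoxy)phenol (B3 hydroxyl free, B5 ethyl ether) | COc1cc(OC)c(Oc2cc(O)c(Oc3cc(OC)c(OC)c(OC)c3Oc3cc(OC)c(Oc4cc(OC)c(OC)c(OC)c4Oc4cc(OC)c(Oc5cc(OC)c(OC)c(OC)c5)c(OC)c4)c(OC)c3)c(OCC)c2)c(OC)c1 | intermediate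
36 | target heptamer CNP0292517.0 (all eighteen hydroxyls free) | Oc1cc(O)c(Oc2cc(O)c(Oc3cc(O)c(O)c(O)c3Oc3cc(O)c(Oc4cc(O)c(O)c(O)c4Oc4cc(O)c(Oc5cc(O)c(O)c(O)c5)c(O)c4)c(O)c3)c(O)c2)c(O)c1 | target

Total step count: 15. Longest linear sequence: 12 steps (steps 1–10, 14 and 15); steps 11–13 are the three-step ring A branch.

Steps most likely to fail

1. Step 14. The vinylketene may be lost to dimerisation or to O-acylation of the newly formed phenol, and the terminal ynol ether may polymerise before the [2+2] occurs. The fallback sets out from 15 and returns at 36, attaching rings B and A by arylation instead. Phenol 15 would be coupled with bromide 2 under the conditions of step 5 to give the BCDEFG aldehyde F1. Baeyer–Villiger oxidation with mCPBA would give the BCDEFG aryl formate F2, and methanolysis the BCDEFG phenol F3. A further Ullmann coupling with 2-iodo-1,3,5-trimethoxybenzene (CuI, picolinic acid, K3PO4, DMSO, 110 °C) would give the octadecamethyl ether of the target F4. BBr3 as in step 15 would then deliver 36.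

2. Step 5. C–O bond formation at a bromide flanked by two methoxy groups, with a phenoxide that itself carries an ortho aryloxy group, may be so slow that hydrodebromination and phenol oxidation outrun the coupling. The fallback sets out from 9 and returns at 10, reversing the polarity so that the crowded ring D supplies the oxygen. Phenol 9 would be converted with Tf2O and pyridine into the EFG aryl triflate F5. Miyaura borylation (B2pin2, PdCl2(dppf), KOAc, dioxane, 80 °C) would give the EFG pinacol boronate F6, and NaIO4/NH4OAc in aqueous acetone the EFG boronic acid F7. Chan–Lam coupling of F7 with 4-hydroxy-3,5-dimethoxybenzaldehyde (Cu(OAc)2, pyridine, 4 Å molecular sieves, air, CH2Cl2, rt) would then give 10.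

3. Step 15. Some of the seventeen alkyl ethers may be cleaved incompletely and the free polyphenol may oxidise in air during isolation, which would leave mixtures that cannot be separated. The fallback sets out from 35 and returns at 36, isolating the product as a stable derivative. The crude product of the BBr3 treatment would be acetylated without purification (Ac2O, pyridine, DMAP cat.) to the octadecaacetate of the target F8. This would be purified by chromatography on silica, where under-dealkylated material separates. Deacetylation with HCl in MeOH at rt under Ar would then release 36.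

Further compounds
F1 | step 14 | BCDEFG aldehyde, 3,5-dimethoxy-4-(CDEFG-O)benzaldehyde | O=Cc1cc(OC)c(Oc2cc(OC)c(OC)c(OC)c2Oc2cc(OC)c(Oc3cc(OC)c(OC)c(OC)c3Oc3cc(OC)c(Oc4cc(OC)c(OC)c(OC)c4)c(OC)c3)c(OC)c2)c(OC)c1
F2 | step 14 | BCDEFG aryl formate, 3,5-dimethoxy-4-(CDEFG-O)phenyl formate | O=COc1cc(OC)c(Oc2cc(OC)c(OC)c(OC)c2Oc2cc(OC)c(Oc3cc(OC)c(OC)c(OC)c3Oc3cc(OC)c(Oc4cc(OC)c(OC)c(OC)c4)c(OC)c3)c(OC)c2)c(OC)c1
F3 | step 14 | BCDEFG phenol, 3,5-dimethoxy-4-(CDEFG-O)phenol | Oc1cc(OC)c(Oc2cc(OC)c(OC)c(OC)c2Oc2cc(OC)c(Oc3cc(OC)c(OC)c(OC)c3Oc3cc(OC)c(Oc4cc(OC)c(OC)c(OC)c4)c(OC)c3)c(OC)c2)c(OC)c1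
F4 | step 14 | octadecamethyl ether of the target | COc1cc(OC)c(Oc2cc(OC)c(Oc3cc(OC)c(OC)c(OC)c3Oc3cc(OC)c(Oc4cc(OC)c(OC)c(OC)c4Oc4cc(OC)c(Oc5cc(OC)c(OC)c(OC)c5)c(OC)c4)c(OC)c3)c(OC)c2)c(OC)c1
F5 | step 5 | EFG aryl triflate, 3,4,5-trimethoxy-2-(FG-O)phenyl trifluoromethanesulfonate | O=S(=O)(Oc1cc(OC)c(OC)c(OC)c1Oc1cc(OC)c(Oc2cc(OC)c(OC)c(OC)c2)c(OC)c1)C(F)(F)F
F6 | step 5 | EFG pinacol boronate, 2-[3,4,5-trimethoxy-2-(FG-O)phenyl]-4,4,5,5-tetramethyl-1,3,2-dioxaborolane | CC1(C)OB(OC1(C)C)c1cc(OC)c(OC)c(OC)c1Oc1cc(OC)c(Oc2cc(OC)c(OC)c(OC)c2)c(OC)c1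
F7 | step 5 | EFG boronic acid, [3,4,5-trimethoxy-2-(FG-O)phenyl]boronic acid | OB(O)c1cc(OC)c(OC)c(OC)c1Oc1cc(OC)c(Oc2cc(OC)c(OC)c(OC)c2)c(OC)c1
F8 | step 15 | octadecaacetate of the target | CC(=O)Oc1cc(OC(C)=O)c(Oc2cc(OC(C)=O)c(Oc3cc(OC(C)=O)c(OC(C)=O)c(OC(C)=O)c3Oc3cc(OC(C)=O)c(Oc4cc(OC(C)=O)c(OC(C)=O)c(OC(C)=O)c4Oc4cc(OC(C)=O)c(Oc5cc(OC(C)=O)c(OC(C)=O)c(OC(C)=O)c5)c(OC(C)=O)c4)c(OC(C)=O)c3)c(OC(C)=O)c2)c(OC(C)=O)c1
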